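**Retrosynthetic overview**
- Target quinone ⇐ Teuber oxidation of a 2-methoxy-6-alkylphenol that already carries the (R)-acetate.
- That phenol ⇐ one-pot alkene hydrogenation and O-debenzylation ⇐ cross metathesis of an (R)-homoallylic acetate with dec-1-ene.
- (R)-Homoallylic alcohol ⇐ Brown asymmetric carbonyl allylation of an arylacetaldehyde; this forms C2–C3 of the side chain and sets the only stereocentre.
- Arylacetaldehyde ⇐ dihydroxylation and periodate cleavage of O-benzyl-o-eugenol ⇐ o-eugenol.
- Rings: none is built; the single six-membered carbocycle is bought with o-eugenol and is oxidised to the quinone in the last step.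

Assumption: the stereocentre of the given SMILES is R (OAc > CH2–quinone > CH2–alkyl > H); o-eugenol, dec-1-ene and (+)-Ipc2BOMe are bought.

**Route**

Step 1
Reactants: 1 2-allyl-6-methoxyphenol (o-eugenol)
Product: 2 2-(benzyloxy)-1-methoxy-3-(prop-2-en-1-yl)benzene
Conditions: BnBr, K2CO3, DMF, rt → 50 °C
Reagents that add atoms: benzyl bromide, BrCc1ccccc1
Why: Williamson ether synthesis: the phenoxide formed with K2CO3 displaces bromide from benzyl bromide (SN2), masking the phenol as a benzyl ether that is inert to the oxidants, the allylborane and the metathesis catalyst ahead and is removed later by hydrogenolysis.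

Step 2
Reactants: 2 2-(benzyloxy)-1-methoxy-3-(prop-2-en-1-yl)benzene
Product: 3 rac-3-[2-(benzyloxy)-3-methoxyphenyl]propane-1,2-diol
Conditions: OsO4 (2 mol%), NMO, acetone/H2O 4:1, rt
Reagents that add atoms: N-methylmorpholine N-oxide, C[N+]1([O-])CCOCC1; water, O (net source of the two hydroxyl oxygens); passed on through catalytic OsO4, O=[Os](=O)(=O)=O
Why: Upjohn dihydroxylation: catalytic OsO4 adds to the isolated terminal alkene in a [3+2] cycloaddition far faster than it touches the arene or the ethers and NMO regenerates it, the new carbinol centre being racemic and of no consequence because step 3 destroys it.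

Step 3
Reactants: 3 rac-3-[2-(benzyloxy)-3-methoxyphenyl]propane-1,2-diol
Product: 4 2-[2-(benzyloxy)-3-methoxyphenyl]acetaldehyde
Conditions: NaIO4, THF/H2O (pH 7 phosphate), 0 °C → rt; extract, dry (MgSO4), use at once
Reagents that add atoms: none
Why: Malaprade glycol cleavage: NaIO4 splits the 1,2-diol through a cyclic periodate ester at neutral pH, releasing the enolisable arylacetaldehyde cleanly with formaldehyde as the only organic by-product, so it can be extracted, dried and used without chromatography.

Step 4
Reactants: 4 2-[2-(benzyloxy)-3-methoxyphenyl]acetaldehyde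
Product: 6 (2R)-1-[2-(benzyloxy)-3-methoxyphenyl]pent-4-en-2-ol, via borinate ester 5 (not isolated)
Conditions: (+)-Ipc2BOMe [(−)-α-pinene series], CH2=CHCH2MgBr, Et2O, 0 °C → rt; then 4, Et2O, −78 °C, 2 h; then aq. NaOH, 30% H2O2, 0 °C → rt
Reagents that add atoms: allylmagnesium bromide, C=CC[Mg]Br
Why: Brown asymmetric allylboration, a carbonyl allylation: the B-allyl borane carrying isopinocampheyl groups of the (−)-α-pinene series transfers its allyl group through a closed chair Zimmerman–Traxler transition state to the Re face of the aldehyde, which joins the arylacetaldehyde fragment to the allyl fragment and sets C2 as R (about 90–95% ee is usual for arylacetaldehydes), the non-basic reagent at −78 °C outrunning enolisation.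

Step 5
Reactants: 6 (2R)-1-[2-(benzyloxy)-3-methoxyphenyl]pent-4-en-2-ol
Product: 7 (2R)-1-[2-(benzyloxy)-3-methoxyphenyl]pent-4-en-2-yl acetate
Conditions: Ac2O, pyridine, DMAP (cat.), CH2Cl2, 0 °C → rt
Reagents that add atoms: acetic anhydride, CC(=O)OC(C)=O
Why: DMAP-catalysed O-acetylation (nucleophilic acyl substitution at the anhydride): only the O–H bond of the secondary alcohol reacts, so the R configuration is retained and the acetate of the target is installed before the phenol is unmasked.

Step 6
Reactants: 7 (2R)-1-[2-(benzyloxy)-3-methoxyphenyl]pent-4-en-2-yl acetate; 8 dec-1-ene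
Product: 9 (2R,4E)-1-[2-(benzyloxy)-3-methoxyphenyl]tridec-4-en-2-yl acetate
Conditions: second-generation Grubbs catalyst RuCl2(=CHPh)(PCy3)[1,3-bis(2,4,6-trimethylphenyl)imidazolidin-2-ylidene] (5 mol%), 8 (4 equiv), CH2Cl2, 40 °C
Reagents that add atoms: none
Why: Olefin cross metathesis: both partners are unhindered terminal alkenes, so a fourfold excess of cheap dec-1-ene and loss of ethylene push 7 to the cross product, whose E/Z ratio does not matter because the double bond is hydrogenated next, while the homoallylic acetate and its stereocentre are untouched.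

Step 7
Reactants: 9 (2R,4E)-1-[2-(benzyloxy)-3-methoxyphenyl]tridec-4-en-2-yl acetate
Product: 11 (2R)-1-(2-hydroxy-3-methoxyphenyl)tridecan-2-yl acetate, via saturated benzyl ether 10 (not isolated)
Conditions: H2 (1 atm), 10% Pd/C, EtOAc/EtOH, rt
Reagents that add atoms: none
Why: Heterogeneous catalytic hydrogenation on Pd/C: the disubstituted alkene is saturated first and the benzylic C–O bond of the aryl benzyl ether is then hydrogenolysed, whereas the secondary acetate, which is neither benzylic nor allylic, and its stereocentre are inert.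

Step 8
Reactants: 11 (2R)-1-(2-hydroxy-3-methoxyphenyl)tridecan-2-yl acetate
Product: 12 (2R)-1-(5-methoxy-3,6-dioxocyclohexa-1,4-dien-1-yl)tridecan-2-yl acetate
Conditions: K2[ON(SO3)2] (Fremy's salt, 2.5 equiv), aq. KH2PO4, acetone, 0 °C → rt
Reagents that add atoms: potassium nitrosodisulfonate K2[ON(SO3)2], [K+].[K+].[O]N(S(=O)(=O)[O-])S(=O)(=O)[O-]
Why: Teuber oxidation: two equivalents of the nitrosodisulfonate radical turn the phenol into the para-quinone (hydrogen abstraction to the phenoxyl radical, radical coupling at the free para carbon, loss of imidodisulfonate), both ortho positions being blocked by OMe and the side chain, and the near-neutral buffer leaves the acetate and the remote R stereocentre alone.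

**Compound list**

1 | 2-allyl-6-methoxyphenol (o-eugenol) | C=CCc1cccc(OC)c1O | starting material
2 | 2-(benzyloxy)-1-methoxy-3-(prop-2-en-1-yl)benzene | C=CCc1cccc(OC)c1OCc1ccccc1 | intermediate
3 | rac-3-[2-(benzyloxy)-3-methoxyphenyl]propane-1,2-diol (racemic, centre lost in step 3) | OCC(O)Cc1cccc(OC)c1OCc1ccccc1 | intermediate
4 | 2-[2-(benzyloxy)-3-methoxyphenyl]acetaldehyde | O=CCc1cccc(OC)c1OCc1ccccc1 | intermediate
5 | (2R)-1-[2-(benzyloxy)-3-methoxyphenyl]pent-4-en-2-yl diisopinocampheylborinate (isopinocampheyl groups of the (−)-α-pinene series) | C=CC[C@H](Cc1cccc(OC)c1OCc1ccccc1)OB([C@H]1C[C@H]2C[C@@H]([C@@H]1C)C2(C)C)[C@H]1C[C@H]2C[C@@H]([C@@H]1C)C2(C)C | intermediate (not isolated)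
6 | (2R)-1-[2-(benzyloxy)-3-methoxyphenyl]pent-4-en-2-ol | C=CC[C@H](Cc1cccc(OC)c1OCc1ccccc1)O | intermediate
7 | (2R)-1-[2-(benzyloxy)-3-methoxyphenyl]pent-4-en-2-yl acetate | C=CC[C@H](Cc1cccc(OC)c1OCc1ccccc1)OC(C)=O | intermediate
8 | dec-1-ene | C=CCCCCCCCC | starting material
9 | (2R,4E)-1-[2-(benzyloxy)-3-methoxyphenyl]tridec-4-en-2-yl acetate (major isomer; the minor 4Z isomer is carried along) | CCCCCCCC/C=C/C[C@H](Cc1cccc(OC)c1OCc1ccccc1)OC(C)=O | intermediate
10 | (2R)-1-[2-(benzyloxy)-3-methoxyphenyl]tridecan-2-yl acetate | CCCCCCCCCCC[C@H](Cc1cccc(OC)c1OCc1ccccc1)OC(C)=O | intermediate (not isolated)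
11 | (2R)-1-(2-hydroxy-3-methoxyphenyl)tridecan-2-yl acetate | CCCCCCCCCCC[C@H](Cc1cccc(OC)c1O)OC(C)=O | intermediate
12 | (2R)-1-(5-methoxy-3,6-dioxocyclohexa-1,4-dien-1-yl)tridecan-2-yl acetate | CCCCCCCCCCC[C@H](CC1=CC(=O)C=C(OC)C1=O)OC(C)=O | target

**Step count and risks**

Total step count: 8. Longest linear sequence: 8 steps (1 → 12).

The three steps most likely to fail:

- **Step 4 (allylboration).** Aldehyde 4 is enolisable and air-sensitive, and the ee can fall short. The fallback sets out from 4 and comes back at 6. The dried extract of step 3 is not stored but reduced at once (NaBH4, MeOH, 0 °C) to the shelf-stable 2-[2-(benzyloxy)-3-methoxyphenyl]ethan-1-ol F1. F1 is then allylated from the alcohol oxidation level by iridium-catalysed transfer-hydrogenative carbonyl allylation: [Ir(cod)Cl]2 (2.5 mol%), (R)-BINAP (5 mol%), 4-chloro-3-nitrobenzoic acid (10 mol%), Cs2CO3 (20 mol%), allyl acetate (10 equiv), THF, 100 °C, sealed tube. The aldehyde then exists only transiently at the metal, and a catalytic chiral ligand instead of a stoichiometric terpene borane controls the face. The choice of (R)-BINAP for the (R)-alcohol is from memory and is not certain; it is checked by Mosher ester analysis of the first batch against Brown-derived 6, and the antipodal ligand is taken if needed.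

- **Step 6 (cross metathesis).** Homodimerisation, incomplete conversion or double-bond migration can erode the yield. The fallback sets out from 7 and comes back at 10. Hydroboration of the terminal alkene with 9-BBN (THF, rt) gives (2R)-1-[2-(benzyloxy)-3-methoxyphenyl]-5-(9-borabicyclo[3.3.1]nonan-9-yl)pentan-2-yl acetate F2. F2 is coupled in the same flask with 1-bromooctane in an alkyl–alkyl Suzuki–Miyaura reaction (Pd(OAc)2, PCy3, K3PO4·H2O, THF, rt). This gives the saturated benzyl ether 10 directly; it is isolated and debenzylated to 11 under the step 7 conditions.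

- **Step 8 (Teuber oxidation).** The radical salt is capricious and the yield of the quinone can be low. The fallback sets out from 11 and comes back at 12, and stays acidic or neutral so the acetate survives. Para-nitrosation (NaNO2, AcOH/EtOH, 0 °C) at the only free position activated by the phenol gives (2R)-1-(2-hydroxy-3-methoxy-5-nitrosophenyl)tridecan-2-yl acetate F3. Reduction with Na2S2O4 (THF/H2O, rt) gives (2R)-1-(5-amino-2-hydroxy-3-methoxyphenyl)tridecan-2-yl acetate F4. Oxidation of F4 with FeCl3 in dilute HCl/Et2O (two-phase, rt) passes through the quinone imine, which hydrolyses to 12.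

**Further compounds**

F1 | step 4 | 2-[2-(benzyloxy)-3-methoxyphenyl]ethan-1-ol | OCCc1cccc(OC)c1OCc1ccccc1
F2 | step 6 | (2R)-1-[2-(benzyloxy)-3-methoxyphenyl]-5-(9-borabicyclo[3.3.1]nonan-9-yl)pentan-2-yl acetate | C(CC[C@H](Cc1cccc(OC)c1OCc1ccccc1)OC(C)=O)B1C2CCCC1CCC2
F3 | step 8 | (2R)-1-(2-hydroxy-3-methoxy-5-nitrosophenyl)tridecan-2-yl acetate | CCCCCCCCCCC[C@H](Cc1cc(N=O)cc(OC)c1O)OC(C)=O
F4 | step 8 | (2R)-1-(5-amino-2-hydroxy-3-methoxyphenyl)tridecan-2-yl acetate | CCCCCCCCCCC[C@H](Cc1cc(N)cc(OC)c1O)OC(C)=O
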